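**Strategy.** Ring B of the target (O1, C2, C3, C3a, C7a) with its 2-hydroxypropan-2-yl group on C2 is a constitutional isomer of a 2,2-dimethylpyran-3-ol, so the dihydrofuran is disconnected to a six-membered chromanol whose carbinol centre comes from one Jacobsen epoxidation of a 2,2-dimethylchromene. In the key step the ring oxygen expels the activated C3 hydroxyl of the dearomatised precursor 13 (4a-allyl, 8-prenyl, 7-methoxy, 6-isobutyryl, hydroxyl trans to allyl), and water opens the resulting oxiranium ion at the tertiary carbon: one operation contracts the pyran to ring B, inverts the carbinol carbon to give C2 and unveils the tertiary alcohol. Epoxidation, allyl-to-prenyl metathesis and enol-ether hydrolysis finish the synthesis.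

Key step: step 9

Remark 1: chroman numbering (O1, C2 to C4, C4a, C5 to C8, C8a) is used up to compound 15, benzofuran numbering (O1, C2, C3, C3a, C4 to C7, C7a) from compound 16 on.
Remark 2 (assumption): the target is drawn as its 4-hydroxy-6-oxo enol; step 12 releases the 6-hydroxy-4-oxo enol, which is the same compound by fast proton transfer within the acyl-1,3-dione. The ring-fusion descriptor changes from S (16 to 19) to R (20) only because the CIP ranking of C4 and C7a changes with the enol form.

Step 1
Reactants: 1 5-methoxyresorcinol; 2 isobutyryl chloride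
Product: 3 1-(2,4-dihydroxy-6-methoxyphenyl)-2-methylpropan-1-one
Conditions: AlCl3 (3 equiv), PhNO2, 0 °C to rt; then ice/aq. HCl
Reagents that add atoms: isobutyryl chloride 2, CC(C)C(Cl)=O
Why: Friedel–Crafts acylation, in which the carbon para to one hydroxyl and ortho to the other (two equivalent sites) is attacked in preference to the carbon between the two hydroxyls, so that 3 should be the main ketone and the symmetric 2,6-dihydroxy-4-methoxy isomer can be removed by chromatography, while the low temperature spares the methyl ether from AlCl3.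

Step 2
Reactants: 3 1-(2,4-dihydroxy-6-methoxyphenyl)-2-methylpropan-1-one; 4 3-methylbut-2-enal
Product: 5 1-(5-hydroxy-7-methoxy-2,2-dimethyl-2H-chromen-6-yl)-2-methylpropan-1-one
Conditions: ethylenediammonium diacetate (10 mol%), toluene, 110 °C
Reagents that add atoms: 3-methylbut-2-enal 4, CC(C)=CC=O
Why: Amine-catalysed chromene annulation (Knoevenagel-type condensation at the ring carbon flanked by both hydroxyls, dehydration to an ortho-quinone methide and 6π oxa-electrocyclisation), which should close through the free para hydroxyl because this leaves the other hydroxyl hydrogen-bonded to the ketone.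

Step 3
Reactants: 5 1-(5-hydroxy-7-methoxy-2,2-dimethyl-2H-chromen-6-yl)-2-methylpropan-1-one
Product: 6 1-[(3R,4R)-3,4-epoxy-5-hydroxy-7-methoxy-2,2-dimethyl-3,4-dihydro-2H-chromen-6-yl]-2-methylpropan-1-one
Conditions: (R,R)-(salen)MnCl [(R,R)-N,N'-bis(3,5-di-tert-butylsalicylidene)cyclohexane-1,2-diamine manganese chloride, trivalent manganese] (5 mol%), mCPBA (2 equiv), N-methylmorpholine N-oxide (5 equiv), CH2Cl2, −78 °C
Reagents that add atoms: mCPBA, OOC(=O)c1cccc(Cl)c1
Why: Jacobsen epoxidation of a cis-disubstituted, aryl-conjugated olefin, for which 2,2-dimethylchromenes are the best substrate class: the (R,R)-salen complex should deliver oxygen to the face that gives the (3R,4R)-oxide and so sets the C3 carbinol centre of the whole route, while the anhydrous peracid/N-oxide protocol avoids hypochlorite (chlorination at C8) and buffers the acid-labile benzylic epoxide.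

Step 4
Reactants: 6 1-[(3R,4R)-3,4-epoxy-5-hydroxy-7-methoxy-2,2-dimethyl-3,4-dihydro-2H-chromen-6-yl]-2-methylpropan-1-one
Product: 7 1-[(3R)-3,5-dihydroxy-7-methoxy-2,2-dimethyl-3,4-dihydro-2H-chromen-6-yl]-2-methylpropan-1-one
Conditions: H2 (1 atm), Pd/C (10 wt%), EtOAc, rt
Reagents that add atoms: none
Why: Catalytic hydrogenolysis cleaves only the benzylic C4–O bond of the aryl epoxide, so that C3 keeps its oxygen and its R configuration, and the hydrogen-bonded aryl ketone is not reduced under these mild conditions.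

Step 5
Reactants: 7 1-[(3R)-3,5-dihydroxy-7-methoxy-2,2-dimethyl-3,4-dihydro-2H-chromen-6-yl]-2-methylpropan-1-one; 8 2-methylbut-3-en-2-ol
Product: 9 1-[(3R)-3,5-dihydroxy-7-methoxy-2,2-dimethyl-8-(3-methylbut-2-en-1-yl)-3,4-dihydro-2H-chromen-6-yl]-2-methylpropan-1-one
Conditions: BF3·OEt2 (0.3 equiv), 1,4-dioxane, rt
Reagents that add atoms: 2-methylbut-3-en-2-ol 8, CC(C)(O)C=C
Why: Friedel–Crafts prenylation by the dimethylallyl cation formed from the tertiary allylic alcohol, which can only attack C8, the single unsubstituted ring carbon (ortho to OMe and O1, para to OH), and whose product cannot cyclise further because neither neighbour of C8 carries a free hydroxyl.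

Step 6
Reactants: 9 1-[(3R)-3,5-dihydroxy-7-methoxy-2,2-dimethyl-8-(3-methylbut-2-en-1-yl)-3,4-dihydro-2H-chromen-6-yl]-2-methylpropan-1-one
Product: 10 1-[(3R)-3-(tert-butyldimethylsilyloxy)-5-hydroxy-7-methoxy-2,2-dimethyl-8-(3-methylbut-2-en-1-yl)-3,4-dihydro-2H-chromen-6-yl]-2-methylpropan-1-one
Conditions: TBSOTf (1.2 equiv), 2,6-lutidine, CH2Cl2, −78 °C
Reagents that add atoms: tert-butyldimethylsilyl triflate, CC(C)(C)[Si](C)(C)OS(=O)(=O)C(F)(F)F
Why: Silylation of the secondary alcohol by a silyl triflate and a hindered base, selective because the phenol is tied up in a hydrogen bond to the ketone and flanked on both sides, and it installs the bulky group that steers step 7.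

Step 7
Reactants: 10 1-[(3R)-3-(tert-butyldimethylsilyloxy)-5-hydroxy-7-methoxy-2,2-dimethyl-8-(3-methylbut-2-en-1-yl)-3,4-dihydro-2H-chromen-6-yl]-2-methylpropan-1-one; 11 allyl bromide
Product: 12 (3R,4aS)-4a-allyl-3-(tert-butyldimethylsilyloxy)-7-methoxy-2,2-dimethyl-8-(3-methylbut-2-en-1-yl)-6-(2-methylpropanoyl)-3,4-dihydro-2H-chromen-5(4aH)-one (silyloxy trans to allyl)
Conditions: LiN(SiMe3)2 (1.1 equiv), toluene, −78 °C; then 11 (3 equiv), −78 to 0 °C
Reagents that add atoms: allyl bromide 11, C=CCBr
Why: Alkylative dearomatisation (SN2 C-allylation of a lithium phenoxide at a substituted ortho carbon, as known for acylphloroglucinols): the contact ion pair in toluene should favour the ortho carbon C4a over the para carbon C8 and over oxygen, C6 is deactivated by its acyl group, and the silyl ether, pseudo-axial next to the gem-dimethyl carbon, blocks one face of C4a so that allyl enters anti to it and sets C4a as S (allyl trans to O3).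

Step 8
Reactants: 12 (3R,4aS)-4a-allyl-3-(tert-butyldimethylsilyloxy)-7-methoxy-2,2-dimethyl-8-(3-methylbut-2-en-1-yl)-6-(2-methylpropanoyl)-3,4-dihydro-2H-chromen-5(4aH)-one
Product: 13 (3R,4aS)-4a-allyl-3-hydroxy-7-methoxy-2,2-dimethyl-8-(3-methylbut-2-en-1-yl)-6-(2-methylpropanoyl)-3,4-dihydro-2H-chromen-5(4aH)-one (hydroxyl trans to allyl)
Conditions: HF·pyridine, pyridine, THF, 0 °C to rt
Reagents that add atoms: none
Why: Fluoride cleaves the Si–O bond (desilylation), and pyridine-buffered HF is neither basic enough to disturb the dienone nor acidic enough to hydrolyse the methyl enol ether or protonate the prenyl group, so that the alcohol is released only directly before its activation and no stereocentre is touched.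

Step 9
Reactants: 13 (3R,4aS)-4a-allyl-3-hydroxy-7-methoxy-2,2-dimethyl-8-(3-methylbut-2-en-1-yl)-6-(2-methylpropanoyl)-3,4-dihydro-2H-chromen-5(4aH)-one
Product: 16 (2S,3aS)-3a-allyl-2-(2-hydroxypropan-2-yl)-6-methoxy-7-(3-methylbut-2-en-1-yl)-5-(2-methylpropanoyl)-2,3-dihydro-1-benzofuran-4(3aH)-one, via C3 triflate 14 (not isolated), via bicyclic oxiranium triflate 15 (not isolated)
Conditions: Tf2O (1.2 equiv), 2,6-di-tert-butyl-4-methylpyridine (3 equiv), CH2Cl2, −78 °C; then THF/H2O (4:1), −78 to 0 °C
Reagents that add atoms: water, O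
Why: Proposed new method: triflation turns the equatorial C3 hydroxyl of 13 into the leaving group of 14, whose C3–O bond is antiperiplanar to the ring bond C2–O1 in the half-chair that carries the angular allyl group axial, so that O1 displaces triflate from the rear and water then opens the oxiranium ion 15 at its tertiary, more cation-stabilising carbon, which detaches O1 from CMe2 and leaves the tertiary alcohol there. The closest known reaction type is the ring contraction of tetrahydropyran-3-yl and 2,2-dimethylchroman-3-yl sulfonates through bicyclic oxiranium ions (the reverse of the tetrahydrofuran-to-tetrahydropyran ring expansion); new here is that the participating atom is the ring oxygen of a dienone, a doubly vinylogous ester oxygen that is less nucleophilic but still carries an in-plane lone pair. Ring B is closed by the new O1–C3 bond in a formal 5-exo-tet mode, the same bond first completing the transient three-membered oxiranium ring 3-exo-tet. The only new stereocentre, C2 of 16, arises by clean inversion of the (3R) carbinol carbon set in step 3 and therefore comes out S, trans to the untouched allyl group on C3a. The step needs neighbouring-group participation to win over 1,2-methyl shift, elimination, attack by other nucleophiles and acid damage: an equatorial leaving group has only ring bonds anti to it (an axial one would align a C2 methyl and H4 instead), the C5 carbonyl lies on the same face as the leaving group and cannot reach its rear, the C4a substituent is allyl and not the more nucleophilic prenyl, and the hindered pyridine keeps the C8 prenyl group and the enol ether free of triflic acid. Water attacks the tertiary carbon of 15 because the positive charge is concentrated there, and attack at C3 would merely return 13.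

Step 10
Reactants: 16 (2S,3aS)-3a-allyl-2-(2-hydroxypropan-2-yl)-6-methoxy-7-(3-methylbut-2-en-1-yl)-5-(2-methylpropanoyl)-2,3-dihydro-1-benzofuran-4(3aH)-one
Product: 17 (2S,3aS)-3a-allyl-7-{[(2R)-3,3-dimethyloxiran-2-yl]methyl}-2-(2-hydroxypropan-2-yl)-6-methoxy-5-(2-methylpropanoyl)-2,3-dihydro-1-benzofuran-4(3aH)-one
Conditions: D-fructose-derived Shi ketone (30 mol%), KHSO5 (as Oxone, 2KHSO5·KHSO4·K2SO4; 1.4 equiv), K2CO3, Bu4NHSO4 (cat.), MeCN/CH2(OMe)2/aq. Na2B4O7 buffer (pH 10.5), 0 °C
Reagents that add atoms: potassium peroxymonosulfate, [K+].[O-]S(=O)(=O)OO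
Why: Shi epoxidation, in which the chiral dioxirane attacks the electron-rich trisubstituted prenyl olefin through a spiro transition state and should give the R epoxide under catalyst control (the resident centres are remote), while the monosubstituted allyl olefin is a poor substrate for this catalyst and the ring double bonds are deactivated push-pull enol ethers.

Step 11
Reactants: 17 (2S,3aS)-3a-allyl-7-{[(2R)-3,3-dimethyloxiran-2-yl]methyl}-2-(2-hydroxypropan-2-yl)-6-methoxy-5-(2-methylpropanoyl)-2,3-dihydro-1-benzofuran-4(3aH)-one; 18 2-methyl-2-butene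
Product: 19 (2S,3aS)-7-{[(2R)-3,3-dimethyloxiran-2-yl]methyl}-2-(2-hydroxypropan-2-yl)-6-methoxy-3a-(3-methylbut-2-en-1-yl)-5-(2-methylpropanoyl)-2,3-dihydro-1-benzofuran-4(3aH)-one
Conditions: second-generation Grubbs catalyst (H2IMes)(PCy3)Cl2Ru=CHPh (5 mol%), 18 (excess)/CH2Cl2, 35 °C
Reagents that add atoms: 2-methyl-2-butene 18, CC=C(C)C
Why: Olefin cross-metathesis of the terminal allyl olefin against an excess of 2-methyl-2-butene, the standard allyl-to-prenyl conversion, which tolerates the trisubstituted epoxide, the tertiary alcohol and the vinylogous ester, stops at the trisubstituted product and runs cool enough to avoid sigmatropic shifts of the dienone.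

Step 12
Reactants: 19 (2S,3aS)-7-{[(2R)-3,3-dimethyloxiran-2-yl]methyl}-2-(2-hydroxypropan-2-yl)-6-methoxy-3a-(3-methylbut-2-en-1-yl)-5-(2-methylpropanoyl)-2,3-dihydro-1-benzofuran-4(3aH)-one
Product: 20 (2S,3aR)-7-{[(2R)-3,3-dimethyloxiran-2-yl]methyl}-4-hydroxy-2-(2-hydroxypropan-2-yl)-3a-(3-methylbut-2-en-1-yl)-5-(2-methylpropanoyl)-2,3-dihydro-1-benzofuran-6(3aH)-one (CNP0395488.1)
Conditions: LiOH·H2O (5 equiv), THF/H2O (3:1), 0 °C to rt; then sat. aq. NH4Cl
Reagents that add atoms: lithium hydroxide monohydrate, [Li+].[OH-].O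
Why: Hydrolysis of a vinylogous ester by addition-elimination: hydroxide adds to C6, which is β to both the ring ketone and the acyl carbonyl, methoxide leaves and the stabilised triketone enolate results, while at room temperature neither hydroxide nor this delocalised enolate should open the trisubstituted epoxide and the mildly acidic NH4Cl quench frees the enol without acid-catalysed cyclisation.

**Compound list**

1 | 5-methoxyresorcinol | COc1cc(O)cc(O)c1 | starting material
2 | isobutyryl chloride | CC(C)C(Cl)=O | starting material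
3 | 1-(2,4-dihydroxy-6-methoxyphenyl)-2-methylpropan-1-one | CC(C)C(=O)c1c(O)cc(O)cc1OC | intermediate
4 | 3-methylbut-2-enal | CC(C)=CC=O | starting material
5 | 1-(5-hydroxy-7-methoxy-2,2-dimethyl-2H-chromen-6-yl)-2-methylpropan-1-one | CC(C)C(=O)c1c(OC)cc2OC(C)(C)C=Cc2c1O | intermediate
6 | 1-[(3R,4R)-3,4-epoxy-5-hydroxy-7-methoxy-2,2-dimethyl-3,4-dihydro-2H-chromen-6-yl]-2-methylpropan-1-one | CC(C)C(=O)c1c(OC)cc2OC(C)(C)[C@@H]3O[C@@H]3c2c1O | intermediate
7 | 1-[(3R)-3,5-dihydroxy-7-methoxy-2,2-dimethyl-3,4-dihydro-2H-chromen-6-yl]-2-methylpropan-1-one | CC(C)C(=O)c1c(OC)cc2OC(C)(C)[C@H](O)Cc2c1O | intermediate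
8 | 2-methylbut-3-en-2-ol | CC(C)(O)C=C | starting material
9 | 1-[(3R)-3,5-dihydroxy-7-methoxy-2,2-dimethyl-8-(3-methylbut-2-en-1-yl)-3,4-dihydro-2H-chromen-6-yl]-2-methylpropan-1-one | CC(C)C(=O)c1c(OC)c(CC=C(C)C)c2OC(C)(C)[C@H](O)Cc2c1O | intermediate
10 | 1-[(3R)-3-(tert-butyldimethylsilyloxy)-5-hydroxy-7-methoxy-2,2-dimethyl-8-(3-methylbut-2-en-1-yl)-3,4-dihydro-2H-chromen-6-yl]-2-methylpropan-1-one | CC(C)C(=O)c1c(OC)c(CC=C(C)C)c2OC(C)(C)[C@H](O[Si](C)(C)C(C)(C)C)Cc2c1O | intermediate
11 | allyl bromide | C=CCBr | starting material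
12 | (3R,4aS)-4a-allyl-3-(tert-butyldimethylsilyloxy)-7-methoxy-2,2-dimethyl-8-(3-methylbut-2-en-1-yl)-6-(2-methylpropanoyl)-3,4-dihydro-2H-chromen-5(4aH)-one | C=CC[C@]12C[C@@H](O[Si](C)(C)C(C)(C)C)C(C)(C)OC1=C(CC=C(C)C)C(OC)=C(C(=O)C(C)C)C2=O | intermediate
13 | (3R,4aS)-4a-allyl-3-hydroxy-7-methoxy-2,2-dimethyl-8-(3-methylbut-2-en-1-yl)-6-(2-methylpropanoyl)-3,4-dihydro-2H-chromen-5(4aH)-one | C=CC[C@]12C[C@@H](O)C(C)(C)OC1=C(CC=C(C)C)C(OC)=C(C(=O)C(C)C)C2=O | intermediate (precursor of the key step)
14 | (3R,4aS)-4a-allyl-7-methoxy-2,2-dimethyl-8-(3-methylbut-2-en-1-yl)-6-(2-methylpropanoyl)-5-oxo-3,4,4a,5-tetrahydro-2H-chromen-3-yl trifluoromethanesulfonate | C=CC[C@]12C[C@@H](OS(=O)(=O)C(F)(F)F)C(C)(C)OC1=C(CC=C(C)C)C(OC)=C(C(=O)C(C)C)C2=O | intermediate (not isolated)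
15 | bicyclic oxiranium triflate (O1 bridging C2 and C3 of the former pyran, C3 inverted) | C=CC[C@]12C[C@@H]3[O+](C3(C)C)C1=C(CC=C(C)C)C(OC)=C(C(=O)C(C)C)C2=O.[O-]S(=O)(=O)C(F)(F)F | intermediate (not isolated)
16 | (2S,3aS)-3a-allyl-2-(2-hydroxypropan-2-yl)-6-methoxy-7-(3-methylbut-2-en-1-yl)-5-(2-methylpropanoyl)-2,3-dihydro-1-benzofuran-4(3aH)-one | C=CC[C@]12C[C@@H](C(C)(C)O)OC1=C(CC=C(C)C)C(OC)=C(C(=O)C(C)C)C2=O | intermediate (product of the key step)
17 | (2S,3aS)-3a-allyl-7-{[(2R)-3,3-dimethyloxiran-2-yl]methyl}-2-(2-hydroxypropan-2-yl)-6-methoxy-5-(2-methylpropanoyl)-2,3-dihydro-1-benzofuran-4(3aH)-one | C=CC[C@]12C[C@@H](C(C)(C)O)OC1=C(C[C@H]3OC3(C)C)C(OC)=C(C(=O)C(C)C)C2=O | intermediate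
18 | 2-methyl-2-butene | CC=C(C)C | starting material
19 | (2S,3aS)-7-{[(2R)-3,3-dimethyloxiran-2-yl]methyl}-2-(2-hydroxypropan-2-yl)-6-methoxy-3a-(3-methylbut-2-en-1-yl)-5-(2-methylpropanoyl)-2,3-dihydro-1-benzofuran-4(3aH)-one | CC(C)=CC[C@]12C[C@@H](C(C)(C)O)OC1=C(C[C@H]3OC3(C)C)C(OC)=C(C(=O)C(C)C)C2=O | intermediate
20 | (2S,3aR)-7-{[(2R)-3,3-dimethyloxiran-2-yl]methyl}-4-hydroxy-2-(2-hydroxypropan-2-yl)-3a-(3-methylbut-2-en-1-yl)-5-(2-methylpropanoyl)-2,3-dihydro-1-benzofuran-6(3aH)-one | CC(C)=CC[C@]12C[C@@H](C(C)(C)O)OC1=C(C[C@H]1OC1(C)C)C(=O)C(C(=O)C(C)C)=C2O | target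

**Total step count:** 12. **Longest linear sequence:** 12 steps (1 to 20).

**Steps most likely to fail**

Step 9. The conjugated ring oxygen may participate too slowly, so that ionisation of the triflate is taken over by 1,2-methyl migration from C2, by elimination towards C4, or by plain hydrolysis back to the alcohol. The fallback contracts the ring while it is still aromatic, where the participating atom is an aryl ether oxygen as in the known chroman-3-yl sulfonate contractions, and dearomatises afterwards. It sets out from 9: selective triflation of the secondary alcohol (Tf2O, 2,6-lutidine, CH2Cl2, −78 °C; the hydrogen-bonded phenol should not react) and warming in aqueous THF should give the dihydrobenzofuran carbinol 1-[(2S)-4-hydroxy-2-(2-hydroxypropan-2-yl)-6-methoxy-7-(3-methylbut-2-en-1-yl)-2,3-dihydro-1-benzofuran-5-yl]-2-methylpropan-1-one F1. Alkylative dearomatisation of its dilithium salt (LiN(SiMe3)2, 2.2 equiv, toluene/THF, then allyl bromide 11, −78 to 0 °C), with allyl entering anti to the C2 side chain, comes back to the route at 16.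

Step 7. Allylation may go to the para carbon C8 or to oxygen instead of the ortho carbon C4a, and the silyl ether may discriminate the two faces of C4a too weakly. The fallback replaces the SN2 alkylation by a π-allyl electrophile delivered inside an ion pair. It sets out from 10, which is acylated with allyl chloroformate (pyridine, DMAP, CH2Cl2) to the aryl allyl carbonate F2. Decarboxylative allylic dearomatisation with Pd2(dba)3 and a chiral bis(2-diphenylphosphinobenzoyl)-1,2-diaminocyclohexane (Trost) ligand in toluene at rt then comes back to the route at 12. Zerovalent palladium ionises the carbonate, CO2 is lost, and the phenoxide/π-allyl pair should collapse at the adjacent ortho carbon; the ligand enantiomer that reinforces the substrate bias is chosen after testing both.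

Step 12. The neighbouring triketone enolate or hydroxide may open the epoxide during hydrolysis, or the freed enol may cyclise onto it on acidification. The fallback exchanges the methyl group for a fluoride-cleavable group before the epoxide exists. It sets out from 16: LiOH·H2O in aqueous dioxane (no epoxide present yet) should give the free triketone F3. Mitsunobu etherification of its acidic enol with 2-(trimethylsilyl)ethanol (PPh3, diisopropyl azodicarboxylate, THF, 0 °C; an O4 regioisomer would converge later) gives the silylethyl enol ether F4. Shi epoxidation under the conditions of step 10 gives the epoxide F5, and cross-metathesis under the conditions of step 11 gives the prenyl compound F6. Bu4NF in THF at 0 °C then fragments the silylethyl ether to ethene, Me3SiF and the enolate, which after a pH 6 buffer quench comes back to the route at 20.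

**Further compounds**

F1 | step 9 | 1-[(2S)-4-hydroxy-2-(2-hydroxypropan-2-yl)-6-methoxy-7-(3-methylbut-2-en-1-yl)-2,3-dihydro-1-benzofuran-5-yl]-2-methylpropan-1-one | CC(C)C(=O)c1c(OC)c(CC=C(C)C)c2O[C@H](C(C)(C)O)Cc2c1O
F2 | step 7 | allyl (3R)-3-(tert-butyldimethylsilyloxy)-7-methoxy-2,2-dimethyl-8-(3-methylbut-2-en-1-yl)-6-(2-methylpropanoyl)-3,4-dihydro-2H-chromen-5-yl carbonate | CC(C)C(=O)c1c(OC)c(CC=C(C)C)c2OC(C)(C)[C@H](O[Si](C)(C)C(C)(C)C)Cc2c1OC(=O)OCC=C
F3 | step 12 | (2S,3aR)-3a-allyl-4-hydroxy-2-(2-hydroxypropan-2-yl)-7-(3-methylbut-2-en-1-yl)-5-(2-methylpropanoyl)-2,3-dihydro-1-benzofuran-6(3aH)-one | C=CC[C@]12C[C@@H](C(C)(C)O)OC1=C(CC=C(C)C)C(=O)C(C(=O)C(C)C)=C2O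
F4 | step 12 | (2S,3aS)-3a-allyl-2-(2-hydroxypropan-2-yl)-7-(3-methylbut-2-en-1-yl)-5-(2-methylpropanoyl)-6-[2-(trimethylsilyl)ethoxy]-2,3-dihydro-1-benzofuran-4(3aH)-one | C=CC[C@]12C[C@@H](C(C)(C)O)OC1=C(CC=C(C)C)C(OCC[Si](C)(C)C)=C(C(=O)C(C)C)C2=O
F5 | step 12 | (2S,3aS)-3a-allyl-7-{[(2R)-3,3-dimethyloxiran-2-yl]methyl}-2-(2-hydroxypropan-2-yl)-5-(2-methylpropanoyl)-6-[2-(trimethylsilyl)ethoxy]-2,3-dihydro-1-benzofuran-4(3aH)-one | C=CC[C@]12C[C@@H](C(C)(C)O)OC1=C(C[C@H]3OC3(C)C)C(OCC[Si](C)(C)C)=C(C(=O)C(C)C)C2=O
F6 | step 12 | (2S,3aS)-7-{[(2R)-3,3-dimethyloxiran-2-yl]methyl}-2-(2-hydroxypropan-2-yl)-3a-(3-methylbut-2-en-1-yl)-5-(2-methylpropanoyl)-6-[2-(trimethylsilyl)ethoxy]-2,3-dihydro-1-benzofuran-4(3aH)-one | CC(C)=CC[C@]12C[C@@H](C(C)(C)O)OC1=C(C[C@H]3OC3(C)C)C(OCC[Si](C)(C)C)=C(C(=O)C(C)C)C2=O
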